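The pyranone ring of the flavanone (O1, C2, C3, C4, C4a, C8a) is cut at its two bonds to ring A, C4–C4a and O1–C8a. What remains is an enantiopure β-lactone that already holds O1, C2 (with its S configuration), C3 and C4. In the key step an ortho-fluoroaryllithium (ring A, lithiated between F and OMe) opens this lactone at the acyl carbon and the released alkoxide then displaces the fluoride, so the C4a–C8a edge of ring A is inserted into the O1–C4 bond: a two-atom ring expansion from four to six members with retention at C2. Suzuki coupling with a 6-iodoapigenin bis-MOM ether and deprotection complete the 3'–6'' biflavonoid.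

Key step: step 7

Remark: only C2 is stereogenic in the target; the biaryl axis carries three small ortho oxygen substituents and is treated as freely rotating, so no axial control is planned.

**Step 1**
Reactants: 1 1-(3-bromo-4-hydroxyphenyl)ethanone
Product: 2 1-[3-bromo-4-(methoxymethoxy)phenyl]ethanone
Conditions: MOMCl, i-Pr2NEt, CH2Cl2, 0 °C to rt
Reagents that add atoms: chloromethyl methyl ether, COCCl
Why: O-alkylation of the phenol with the reactive α-chloro ether (MOM protection) masks the acidic OH for the later enolate and organolithium steps.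

**Step 2**
Reactants: 2 1-[3-bromo-4-(methoxymethoxy)phenyl]ethanone
Product: 3 ethyl 3-[3-bromo-4-(methoxymethoxy)phenyl]-3-oxopropanoate
Conditions: NaH, (EtO)2CO, THF, reflux; AcOH quench
Reagents that add atoms: diethyl carbonate, CCOC(=O)OCC
Why: crossed Claisen condensation of the methyl ketone enolate with the non-enolisable carbonate, driven by deprotonation of the β-keto ester formed.

**Step 3**
Reactants: 3 ethyl 3-[3-bromo-4-(methoxymethoxy)phenyl]-3-oxopropanoate
Product: 4 ethyl (3S)-3-[3-bromo-4-(methoxymethoxy)phenyl]-3-hydroxypropanoate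
Conditions: H2 (50 bar), RuCl2[(R)-BINAP] (0.5 mol %), EtOH, 60 °C
Reagents that add atoms: none
Why: Noyori asymmetric hydrogenation of a β-keto ester, in which the ester-chelated ketone is reduced on the face set by the (R)-BINAP ligand; in the 3-aryl series this should give the (S)-carbinol, the future C2.

**Step 4**
Reactants: 4 ethyl (3S)-3-[3-bromo-4-(methoxymethoxy)phenyl]-3-hydroxypropanoate
Product: 5 (3S)-3-[3-bromo-4-(methoxymethoxy)phenyl]-3-hydroxypropanoic acid
Conditions: LiOH·H2O, THF/H2O, 0 °C to rt; then 1 M HCl to pH 3, 0 °C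
Reagents that add atoms: lithium hydroxide, [Li+].[OH-]
Why: saponification by acyl–oxygen cleavage leaves the benzylic stereocentre untouched, and the brief cold acidification should spare the MOM ether.

**Step 5**
Reactants: 5 (3S)-3-[3-bromo-4-(methoxymethoxy)phenyl]-3-hydroxypropanoic acid
Product: 6 (4S)-4-[3-bromo-4-(methoxymethoxy)phenyl]oxetan-2-one
Conditions: PhSO2Cl, pyridine, 0 °C
Reagents that add atoms: none
Why: β-lactonisation by carboxyl activation (mixed sulfonic–carboxylic anhydride, then 4-exo-trig attack of the hydroxyl) does not break the C–O bond at the stereocentre, so the configuration should be retained.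

**Step 6**
Reactants: 7 3-fluoro-5-methoxyphenol
Product: 8 (3-fluoro-5-methoxyphenoxy)triisopropylsilane
Conditions: TIPSCl, imidazole, DMF, rt
Reagents that add atoms: chlorotriisopropylsilane, CC(C)[Si](Cl)(C(C)C)C(C)C
Why: silylation of the phenol gives a bulky, non-coordinating ether that shields its two flanking ring positions in the lithiation that follows.

**Step 7**
Reactants: 8 (3-fluoro-5-methoxyphenoxy)triisopropylsilane; 6 (4S)-4-[3-bromo-4-(methoxymethoxy)phenyl]oxetan-2-one
Product: 11 (2S)-2-[3-bromo-4-(methoxymethoxy)phenyl]-5-methoxy-7-(triisopropylsilyloxy)-2,3-dihydro-4H-chromen-4-one, via aryllithium 9 (not isolated), via lithium keto-alkoxide 10 (not isolated)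
Conditions: 8, n-BuLi (0.95 equiv), THF, −78 °C; cannulate into 6, THF, −78 °C; then DMPU, −78 to 40 °C
Reagents that add atoms: none
Why: Cooperative ortho-lithiation of 8 by fluorine and methoxy (the para OTIPS group neither coordinates nor flanks that site) gives aryllithium 9, a hard nucleophile that attacks the strained acyl carbon of β-lactone 6 (nucleophilic acyl substitution with acyl–oxygen cleavage), and collapse of the tetrahedral intermediate opens the four-membered ring to lithium keto-alkoxide 10. On warming with DMPU the alkoxide oxygen O1 displaces the fluoride ortho to the new ketone by addition–elimination through a Meisenheimer intermediate (intramolecular SNAr, six-membered O–aryl closure), so the net change is insertion of the C4a–C8a edge of ring A into the O1–C4 bond, a four-to-six ring expansion. Both stages are established reaction types run in one flask: organolithium opening of β-lactones to β-hydroxy ketones and alkoxide SNAr cyclisation of β-hydroxy 2-fluoroaryl ketones to chroman-4-ones. No stereocentre is formed; C2 is the lactone C4, whose C–O and C–H bonds are never broken, so the (S) configuration should be carried over with retention. The step needs carbonyl attack instead of alkyl C–O attack (secured by the hard aryllithium at −78 °C and the hindered secondary benzylic carbon), mono-addition (the 2,6-disubstituted aryl ketone is shielded and inverse addition keeps 9 deficient, which also disfavours bromine–lithium exchange), and ring closure faster than retro-aldol cleavage of 10 (no proton source is present, so dehydration is excluded, and LiF formation drives the closure).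

**Step 8**
Reactants: 11 (2S)-2-[3-bromo-4-(methoxymethoxy)phenyl]-5-methoxy-7-(triisopropylsilyloxy)-2,3-dihydro-4H-chromen-4-one
Product: 12 (2S)-5-methoxy-2-[4-(methoxymethoxy)-3-(4,4,5,5-tetramethyl-1,3,2-dioxaborolan-2-yl)phenyl]-7-(triisopropylsilyloxy)-2,3-dihydro-4H-chromen-4-one
Conditions: B2pin2, Pd(dppf)Cl2 (5 mol %), KOAc, 1,4-dioxane, 80 °C
Reagents that add atoms: bis(pinacolato)diboron, CC1(C)OB(OC1(C)C)B1OC(C)(C)C(C)(C)O1
Why: Miyaura borylation of the aryl bromide with the weak base KOAc should leave the base-sensitive flavanone C2 centre intact.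

**Step 9**
Reactants: 13 apigenin (5,7-dihydroxy-2-(4-hydroxyphenyl)-4H-chromen-4-one)
Product: 14 5-hydroxy-7-(methoxymethoxy)-2-[4-(methoxymethoxy)phenyl]-4H-chromen-4-one
Conditions: MOMCl (2.2 equiv), i-Pr2NEt, DMF, 0 °C to rt
Reagents that add atoms: chloromethyl methyl ether, COCCl
Why: selective MOM protection of the two acidic, non-chelated phenols, while the 5-OH, hydrogen-bonded to the C4 carbonyl, stays free.

**Step 10**
Reactants: 14 5-hydroxy-7-(methoxymethoxy)-2-[4-(methoxymethoxy)phenyl]-4H-chromen-4-one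
Product: 15 5-hydroxy-6-iodo-7-(methoxymethoxy)-2-[4-(methoxymethoxy)phenyl]-4H-chromen-4-one
Conditions: NIS, DMF, rt
Reagents that add atoms: N-iodosuccinimide, O=C1CCC(=O)N1I
Why: electrophilic aromatic iodination under neutral conditions, directed ortho to the free 5-OH and therefore to C6 in preference to C8.

**Step 11**
Reactants: 12 (2S)-5-methoxy-2-[4-(methoxymethoxy)-3-(4,4,5,5-tetramethyl-1,3,2-dioxaborolan-2-yl)phenyl]-7-(triisopropylsilyloxy)-2,3-dihydro-4H-chromen-4-one; 15 5-hydroxy-6-iodo-7-(methoxymethoxy)-2-[4-(methoxymethoxy)phenyl]-4H-chromen-4-one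
Product: 16 (2S)-2-[3-{5-hydroxy-7-(methoxymethoxy)-2-[4-(methoxymethoxy)phenyl]-4-oxo-4H-chromen-6-yl}-4-(methoxymethoxy)phenyl]-5-methoxy-7-(triisopropylsilyloxy)-2,3-dihydro-4H-chromen-4-one
Conditions: Pd(OAc)2 (5 mol %), SPhos (10 mol %), K3PO4, toluene/H2O (10:1), 40 °C
Reagents that add atoms: none
Why: Suzuki–Miyaura coupling with a dialkylbiarylphosphine ligand suited to tri-ortho-substituted biaryls, run biphasic at 40 °C so that enolisation at C3 and ring opening of the flavanone stay slow.

**Step 12**
Reactants: 16 (2S)-2-[3-{5-hydroxy-7-(methoxymethoxy)-2-[4-(methoxymethoxy)phenyl]-4-oxo-4H-chromen-6-yl}-4-(methoxymethoxy)phenyl]-5-methoxy-7-(triisopropylsilyloxy)-2,3-dihydro-4H-chromen-4-one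
Product: 18 (2S)-2-{3-[5,7-dihydroxy-2-(4-hydroxyphenyl)-4-oxo-4H-chromen-6-yl]-4-hydroxyphenyl}-7-hydroxy-5-methoxy-2,3-dihydro-4H-chromen-4-one (target), via desilylated tris-MOM ether 17 (not isolated)
Conditions: TBAF, AcOH, THF, 0 °C; then 3 M HCl, MeOH, 45 °C
Reagents that add atoms: none
Why: buffered fluoride cleaves the aryl silyl ether and acid-catalysed transacetalisation to methanol removes the three MOM groups, conditions under which the 5-methyl ether and the C2 centre should be stable.

**Compound list**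

1 | 1-(3-bromo-4-hydroxyphenyl)ethanone | CC(=O)c1ccc(O)c(Br)c1 | starting material
2 | 1-[3-bromo-4-(methoxymethoxy)phenyl]ethanone | CC(=O)c1ccc(OCOC)c(Br)c1 | intermediate
3 | ethyl 3-[3-bromo-4-(methoxymethoxy)phenyl]-3-oxopropanoate | CCOC(=O)CC(=O)c1ccc(OCOC)c(Br)c1 | intermediate
4 | ethyl (3S)-3-[3-bromo-4-(methoxymethoxy)phenyl]-3-hydroxypropanoate | CCOC(=O)C[C@H](O)c1ccc(OCOC)c(Br)c1 | intermediate
5 | (3S)-3-[3-bromo-4-(methoxymethoxy)phenyl]-3-hydroxypropanoic acid | OC(=O)C[C@H](O)c1ccc(OCOC)c(Br)c1 | intermediate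
6 | (4S)-4-[3-bromo-4-(methoxymethoxy)phenyl]oxetan-2-one | O=C1C[C@@H](c2ccc(OCOC)c(Br)c2)O1 | intermediate
7 | 3-fluoro-5-methoxyphenol | COc1cc(O)cc(F)c1 | starting material
8 | (3-fluoro-5-methoxyphenoxy)triisopropylsilane | COc1cc(F)cc(O[Si](C(C)C)(C(C)C)C(C)C)c1 | intermediate
9 | [2-fluoro-6-methoxy-4-(triisopropylsilyloxy)phenyl]lithium (not isolated) | [Li]c1c(F)cc(O[Si](C(C)C)(C(C)C)C(C)C)cc1OC | intermediate
10 | lithium (1S)-1-[3-bromo-4-(methoxymethoxy)phenyl]-3-[2-fluoro-6-methoxy-4-(triisopropylsilyloxy)phenyl]-3-oxopropan-1-olate (not isolated) | [Li+].[O-][C@@H](CC(=O)c1c(F)cc(O[Si](C(C)C)(C(C)C)C(C)C)cc1OC)c1ccc(OCOC)c(Br)c1 | intermediate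
11 | (2S)-2-[3-bromo-4-(methoxymethoxy)phenyl]-5-methoxy-7-(triisopropylsilyloxy)-2,3-dihydro-4H-chromen-4-one | COc1cc(O[Si](C(C)C)(C(C)C)C(C)C)cc2c1C(=O)C[C@@H](c1ccc(OCOC)c(Br)c1)O2 | intermediate
12 | (2S)-5-methoxy-2-[4-(methoxymethoxy)-3-(4,4,5,5-tetramethyl-1,3,2-dioxaborolan-2-yl)phenyl]-7-(triisopropylsilyloxy)-2,3-dihydro-4H-chromen-4-one | COc1cc(O[Si](C(C)C)(C(C)C)C(C)C)cc2c1C(=O)C[C@@H](c1ccc(OCOC)c(B3OC(C)(C)C(C)(C)O3)c1)O2 | intermediate
13 | apigenin | O=c1cc(-c2ccc(O)cc2)oc2cc(O)cc(O)c12 | starting material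
14 | 5-hydroxy-7-(methoxymethoxy)-2-[4-(methoxymethoxy)phenyl]-4H-chromen-4-one | COCOc1ccc(-c2cc(=O)c3c(O)cc(OCOC)cc3o2)cc1 | intermediate
15 | 5-hydroxy-6-iodo-7-(methoxymethoxy)-2-[4-(methoxymethoxy)phenyl]-4H-chromen-4-one | COCOc1ccc(-c2cc(=O)c3c(O)c(I)c(OCOC)cc3o2)cc1 | intermediate
16 | (2S)-2-[3-{5-hydroxy-7-(methoxymethoxy)-2-[4-(methoxymethoxy)phenyl]-4-oxo-4H-chromen-6-yl}-4-(methoxymethoxy)phenyl]-5-methoxy-7-(triisopropylsilyloxy)-2,3-dihydro-4H-chromen-4-one | COc1cc(O[Si](C(C)C)(C(C)C)C(C)C)cc2c1C(=O)C[C@@H](c1ccc(OCOC)c(-c3c(OCOC)cc4oc(-c5ccc(OCOC)cc5)cc(=O)c4c3O)c1)O2 | intermediate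
17 | (2S)-7-hydroxy-2-[3-{5-hydroxy-7-(methoxymethoxy)-2-[4-(methoxymethoxy)phenyl]-4-oxo-4H-chromen-6-yl}-4-(methoxymethoxy)phenyl]-5-methoxy-2,3-dihydro-4H-chromen-4-one (not isolated) | COc1cc(O)cc2c1C(=O)C[C@@H](c1ccc(OCOC)c(-c3c(OCOC)cc4oc(-c5ccc(OCOC)cc5)cc(=O)c4c3O)c1)O2 | intermediate
18 | (2S)-2-{3-[5,7-dihydroxy-2-(4-hydroxyphenyl)-4-oxo-4H-chromen-6-yl]-4-hydroxyphenyl}-7-hydroxy-5-methoxy-2,3-dihydro-4H-chromen-4-one (CNP0332590.1) | COc1cc(O)cc2c1C(=O)C[C@@H](c1ccc(O)c(-c3c(O)cc4oc(-c5ccc(O)cc5)cc(=O)c4c3O)c1)O2 | target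

**Step count and risks**

Total step count: 12. Longest linear sequence: 9 steps (steps 1, 2, 3, 4, 5, 7, 8, 11, 12).

Steps most likely to fail:

1. Step 7 (key step). The lithium keto-alkoxide may cleave by retro-aldol, or recombine with loss of configuration, before it displaces the fluoride. The aryllithium may also act as a base on the lactone or on the new ketone instead of adding once. Fallback, setting out from lactone 6 and returning at 11: the lactone would be opened with MeNH(OMe)·HCl and Me2AlCl (CH2Cl2, 0 °C) to the (3S)-β-hydroxy Weinreb amide F1. Silylation (TESCl, imidazole, DMF) would give the triethylsilyl ether F2. Addition of aryllithium 9 (THF, −78 °C), whose chelated tetrahedral intermediate stops at the ketone stage, would give the 2-fluoroaryl β-silyloxy ketone F3. Catalytic TBAF in DMF at 0 °C would then trigger a desilylative SNAr closure, in which the departing fluoride carries off the silyl group and no stoichiometric free aldolate is present, to give 11.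

2. Step 11. Transmetalation at the tri-ortho-substituted axis may be slow enough that protodeboronation takes over, and the base may enolise C3 and open and reclose the flavanone ring with loss of configuration at C2. Fallback, setting out from bromide 11 and returning at 16: base-free Stille coupling. Stannylation of 11 (Me3SnSnMe3, Pd(PPh3)4, toluene, 100 °C) would give the arylstannane F4, which would be coupled with iodide 15 (Pd2(dba)3, AsPh3, CuI, DMF, 50 °C) to give 16.

3. Step 5. Carboxyl activation in pyridine may be diverted into ionisation of the electron-rich benzylic C–O bond or decarboxylative fragmentation to the styrene, and the lactone may be lost on purification. Fallback, setting out from hydroxy ester 4 and returning at 6: transthioesterification (Me3Al, t-BuSH, CH2Cl2, 0 °C) would give the β-hydroxy S-tert-butyl thioester F5, which would be cyclised under neutral, thiophilic activation (Hg(OCOCF3)2, Na2HPO4, MeCN, rt) to lactone 6 with retention.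

**Further compounds**

F1 | step 7 | (3S)-3-[3-bromo-4-(methoxymethoxy)phenyl]-3-hydroxy-N-methoxy-N-methylpropanamide | CON(C)C(=O)C[C@H](O)c1ccc(OCOC)c(Br)c1
F2 | step 7 | (3S)-3-[3-bromo-4-(methoxymethoxy)phenyl]-N-methoxy-N-methyl-3-(triethylsilyloxy)propanamide | CON(C)C(=O)C[C@H](O[Si](CC)(CC)CC)c1ccc(OCOC)c(Br)c1
F3 | step 7 | (3S)-3-[3-bromo-4-(methoxymethoxy)phenyl]-1-[2-fluoro-6-methoxy-4-(triisopropylsilyloxy)phenyl]-3-(triethylsilyloxy)propan-1-one | CC[Si](CC)(CC)O[C@@H](CC(=O)c1c(F)cc(O[Si](C(C)C)(C(C)C)C(C)C)cc1OC)c1ccc(OCOC)c(Br)c1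
F4 | step 11 | (2S)-5-methoxy-2-[4-(methoxymethoxy)-3-(trimethylstannyl)phenyl]-7-(triisopropylsilyloxy)-2,3-dihydro-4H-chromen-4-one | COc1cc(O[Si](C(C)C)(C(C)C)C(C)C)cc2c1C(=O)C[C@@H](c1ccc(OCOC)c([Sn](C)(C)C)c1)O2
F5 | step 5 | S-tert-butyl (3S)-3-[3-bromo-4-(methoxymethoxy)phenyl]-3-hydroxypropanethioate | CC(C)(C)SC(=O)C[C@H](O)c1ccc(OCOC)c(Br)c1
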